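Ring A, the benzoyl ring (C1 bearing the depside carbonyl, oxygen on C2 and C4, pentyl on C6), is taken as the folded form of a 3,5,7-trioxododecanoyl chain already esterified to O4 of ring B. One aldol-aromatization joins chain C2 to the C7 ketone, forming the C1–C6 bond of ring A and the whole depside skeleton, with the three hydroxyls sorted by hydrogen bonding into one free (ring A O4) and two chelated (O2 of each ring). The precursor is benzyl olivetolate whose O4 carries the open triketo ester, made by trapping a dioxinone-derived acylketene. Selective benzylation, double methylation and hydrogenolysis complete the synthesis.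

Key step: step 5

Assumption: olivetolic acid (2,4-dihydroxy-6-pentylbenzoic acid) is taken as a purchasable starting material; ring B passes through the fold with its hydrogen-bonded C2 hydroxyl free and its carboxyl as the benzyl ester; polycarbonyl compounds are drawn as keto tautomers although they exist largely as enols.

Step 1
Reactants: 1 2,2,6-trimethyl-4H-1,3-dioxin-4-one; 2 acetyl chloride
Product: 4 2,2-dimethyl-6-(2-oxopropyl)-4H-1,3-dioxin-4-one, via lithium dienolate 3 (not isolated)
Conditions: 1 (2 equiv), LiN(SiMe3)2 (2 equiv), THF, −78 °C; then AcCl (1 equiv), −78 °C to rt; aq. HCl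
Reagents that add atoms: none
Why: LiN(SiMe3)2 removes a proton from the C6 methyl group of 1 to give vinylogous dienolate 3, which is C-acylated at its terminal carbon by acetyl chloride in a vinylogous crossed Claisen acylation, the twofold excess of dienolate absorbing the proton of the more acidic product.

Step 2
Reactants: 4 2,2-dimethyl-6-(2-oxopropyl)-4H-1,3-dioxin-4-one; 5 hexanoyl chloride
Product: 7 2,2-dimethyl-6-(2,4-dioxononyl)-4H-1,3-dioxin-4-one, via dilithium dianion 6 (not isolated)
Conditions: 4 (2 equiv), LiN(iPr)2 (4.2 equiv), THF, −78 °C; then hexanoyl chloride (1 equiv), −78 to −30 °C; aq. HCl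
Reagents that add atoms: none
Why: Double deprotonation of 4 gives dianion 6, whose last-formed terminal carbanion is the most nucleophilic site and is acylated by hexanoyl chloride in a dianion crossed Claisen condensation, the dianion being kept in excess because the diketone product consumes one equivalent of base.

Step 3
Reactants: 8 olivetolic acid (2,4-dihydroxy-6-pentylbenzoic acid)
Product: 9 benzyl 2,4-dihydroxy-6-pentylbenzoate
Conditions: BnBr (1.1 equiv), KHCO3 (1.2 equiv), DMF, rt
Reagents that add atoms: benzyl bromide, BrCc1ccccc1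
Why: KHCO3 deprotonates only the carboxylic acid, and the carboxylate is O-alkylated by benzyl bromide in an SN2 esterification that leaves both phenols untouched, the standard way to benzyl 2,4-dihydroxybenzoates used as the alcohol partner of depsides.

Step 4
Reactants: 9 benzyl 2,4-dihydroxy-6-pentylbenzoate; 7 2,2-dimethyl-6-(2,4-dioxononyl)-4H-1,3-dioxin-4-one
Product: 11 benzyl 2-hydroxy-6-pentyl-4-(3,5,7-trioxododecanoyloxy)benzoate, via acylketene 10 (not isolated)
Conditions: 7 added slowly to 9 (1.5 equiv), PhMe, 110 °C; concentrate, use crude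
Reagents that add atoms: none
Why: Thermal retro-hetero-Diels–Alder loss of acetone from 7 releases acylketene 10, which should be captured by O4 of 9 because O2 is tied up in a hydrogen bond to the ester carbonyl and is far less nucleophilic, this being the known addition of phenols to dioxinone-derived acylketenes, with slow addition into excess hot phenol keeping intermolecular capture ahead of self-cyclization of the ketene.

Step 5
Reactants: 11 benzyl 2-hydroxy-6-pentyl-4-(3,5,7-trioxododecanoyloxy)benzoate
Product: 13 benzyl 4-[(2,4-dihydroxy-6-pentylbenzoyl)oxy]-2-hydroxy-6-pentylbenzoate, via cyclic aldol adduct 12 (not isolated)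
Conditions: Et3N (2 equiv), CH2Cl2, 0 °C; then HCl (4 M in dioxane), 0 °C to rt
Reagents that add atoms: none
Why: Triethylamine reversibly enolizes the 1,3-dicarbonyl methylenes, and the C2 carbon between the aryl ester carbonyl C1 and the C3 ketone adds to the C7 ketone to give cyclic aldol adduct 12, after which acid dehydrates the C7 carbinol and the C3 and C5 carbonyls enolize, so that one molecule of water is lost and ring A becomes aromatic irreversibly. The closest known reaction type is the biomimetic intramolecular aldol condensation and aromatization of 3,5,7-triketo esters to 6-alkylresorcylates, applied here to an aryl ester in place of the usual alkyl ester. Ring A closes by a 6-exo-trig attack on the C7 carbonyl, classed as 6-(enolendo) when the nucleophile is drawn as the C2=C3 enolate and as 6-(enolexo) when it is drawn through the ester carbonyl C1, both being favoured modes. No stereocentre is created in the product, because the two centres of adduct 12 are destroyed on aromatization. The step needs chemoselectivity for the C2-to-C7 aldol over Claisen attack of C6 on C1 and over lactonization of the C5 enol oxygen onto C1, either of which would expel the ring B aryloxide; a ketone is a better acceptor than an ester for a stabilized enolate under a weak amine base at 0 °C, the Claisen mode of such chains is known to need alkoxide or hydroxide, and aromatization drains the reversible aldol equilibrium. Once formed, the 2,6-disubstituted benzoate of 13 is shielded and hydrogen-bonded by the new C2 hydroxyl, which should protect the depside link during work-up.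

Step 6
Reactants: 13 benzyl 4-[(2,4-dihydroxy-6-pentylbenzoyl)oxy]-2-hydroxy-6-pentylbenzoate
Product: 14 benzyl 4-{[4-(benzyloxy)-2-hydroxy-6-pentylbenzoyl]oxy}-2-hydroxy-6-pentylbenzoate
Conditions: BnBr (1.05 equiv), K2CO3 (1.1 equiv), acetone, rt
Reagents that add atoms: benzyl bromide, BrCc1ccccc1
Why: Williamson etherification with about one equivalent of base and halide should alkylate only the free and most acidic para hydroxyl of ring A, because the two ortho hydroxyls are held in hydrogen bonds to their ester carbonyls, which is the usual regioselectivity of 2,4-dihydroxybenzoates.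

Step 7
Reactants: 14 benzyl 4-{[4-(benzyloxy)-2-hydroxy-6-pentylbenzoyl]oxy}-2-hydroxy-6-pentylbenzoate
Product: 15 benzyl 4-{[4-(benzyloxy)-2-methoxy-6-pentylbenzoyl]oxy}-2-methoxy-6-pentylbenzoate
Conditions: MeI (excess), K2CO3 (excess), DMF, rt to 40 °C
Reagents that add atoms: iodomethane, CI
Why: With excess base and iodomethane in a dipolar aprotic solvent both hydrogen-bonded salicylate-type hydroxyls should be O-methylated in one Williamson operation, while the anhydrous medium and the 2,6-disubstitution of both benzoates protect the depside and benzyl ester links.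

Step 8
Reactants: 15 benzyl 4-{[4-(benzyloxy)-2-methoxy-6-pentylbenzoyl]oxy}-2-methoxy-6-pentylbenzoate
Product: 16 4-O-demethylplanaic acid, 4-[(4-hydroxy-2-methoxy-6-pentylbenzoyl)oxy]-2-methoxy-6-pentylbenzoic acid
Conditions: H2 (1 atm), Pd/C (10%), EtOAc, rt
Reagents that add atoms: none
Why: Catalytic hydrogenolysis over palladium on carbon should cleave the benzyl ether and the benzyl ester together, while the aryl ester, the methyl ethers and the arene rings are inert and the non-alcoholic solvent excludes alcoholysis of the depside.

Compound list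
1 | 2,2,6-trimethyl-4H-1,3-dioxin-4-one | CC1=CC(=O)OC(C)(C)O1 | starting material
2 | acetyl chloride | CC(=O)Cl | starting material
3 | lithium dienolate of 1 (lithium 2,2-dimethyl-6-methylidene-6H-1,3-dioxin-4-olate) | [Li+].C=C1C=C([O-])OC(C)(C)O1 | intermediate (not isolated)
4 | 2,2-dimethyl-6-(2-oxopropyl)-4H-1,3-dioxin-4-one | CC(=O)CC1=CC(=O)OC(C)(C)O1 | intermediate
5 | hexanoyl chloride | CCCCCC(=O)Cl | starting material
6 | dilithium dianion of 4 (side-chain enolate plus ring dienolate) | [Li+].[Li+].C=C([O-])C=C1C=C([O-])OC(C)(C)O1 | intermediate (not isolated)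
7 | 2,2-dimethyl-6-(2,4-dioxononyl)-4H-1,3-dioxin-4-one | CCCCCC(=O)CC(=O)CC1=CC(=O)OC(C)(C)O1 | intermediate
8 | olivetolic acid, 2,4-dihydroxy-6-pentylbenzoic acid | CCCCCc1cc(O)cc(O)c1C(=O)O | starting material
9 | benzyl 2,4-dihydroxy-6-pentylbenzoate | CCCCCc1cc(O)cc(O)c1C(=O)OCc1ccccc1 | intermediate
10 | acylketene, 3,5,7-trioxododec-1-en-1-one | CCCCCC(=O)CC(=O)CC(=O)C=C=O | intermediate (not isolated)
11 | benzyl 2-hydroxy-6-pentyl-4-(3,5,7-trioxododecanoyloxy)benzoate | CCCCCC(=O)CC(=O)CC(=O)CC(=O)Oc1cc(CCCCC)c(C(=O)OCc2ccccc2)c(O)c1 | intermediate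
12 | 4-(benzyloxycarbonyl)-3-hydroxy-5-pentylphenyl 2-hydroxy-4,6-dioxo-2-pentylcyclohexane-1-carboxylate (transient mixture of diastereomers, no configuration defined) | CCCCCC1(O)CC(=O)CC(=O)C1C(=O)Oc1cc(CCCCC)c(C(=O)OCc2ccccc2)c(O)c1 | intermediate (not isolated)
13 | benzyl 4-[(2,4-dihydroxy-6-pentylbenzoyl)oxy]-2-hydroxy-6-pentylbenzoate | CCCCCc1cc(O)cc(O)c1C(=O)Oc1cc(CCCCC)c(C(=O)OCc2ccccc2)c(O)c1 | intermediate
14 | benzyl 4-{[4-(benzyloxy)-2-hydroxy-6-pentylbenzoyl]oxy}-2-hydroxy-6-pentylbenzoate | CCCCCc1cc(OCc2ccccc2)cc(O)c1C(=O)Oc1cc(CCCCC)c(C(=O)OCc2ccccc2)c(O)c1 | intermediate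
15 | benzyl 4-{[4-(benzyloxy)-2-methoxy-6-pentylbenzoyl]oxy}-2-methoxy-6-pentylbenzoate | CCCCCc1cc(OCc2ccccc2)cc(OC)c1C(=O)Oc1cc(CCCCC)c(C(=O)OCc2ccccc2)c(OC)c1 | intermediate
16 | 4-O-demethylplanaic acid (achiral, no stereocentres) | CCCCCc1cc(OC(=O)c2c(CCCCC)cc(O)cc2OC)cc(OC)c1C(=O)O | target

Total step count: 8. Longest linear sequence: 7 steps (1 → 4 → 7 → 11 → 13 → 14 → 15 → 16, that is steps 1, 2, 4, 5, 6, 7 and 8, with 9 from step 3 entering at step 4).

Steps most likely to fail

Step 5. The ring B aryloxide may be lost before ring A forms, through Claisen closure of C6 onto C1, through lactonization of an enol oxygen onto C1, or through base-induced cleavage of the activated aryl ester. The fallback folds ring A where no aryloxide can leave and makes the depside bond afterwards. It sets out from 7, which on treatment with Et3N in CH2Cl2 should undergo the known cycloaromatization of diketo-dioxinones to 7-hydroxy-2,2-dimethyl-5-pentyl-4H-1,3-benzodioxin-4-one F1. Benzylation (BnBr, K2CO3, acetone) gives 7-(benzyloxy)-2,2-dimethyl-5-pentyl-4H-1,3-benzodioxin-4-one F2. Hydrolysis with KOH in aqueous DMSO and cold acidification release 4-(benzyloxy)-2-hydroxy-6-pentylbenzoic acid F3. Carbodiimide esterification of F3 with O4 of 9 (DCC, toluene) comes back to the route at 14, from which steps 7 and 8 follow unchanged.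

Step 4. The acylketene may be consumed by attack of its own enol oxygen (pyranone formation) or by dimerization faster than the weakly nucleophilic phenol adds, and some acylation at O2 may occur. The fallback gives up the ketene and forms the aryl ester by classical acylation with a finished ring A acid. It sets out from 9, which is benzylated at the free para hydroxyl (BnBr, K2CO3, acetone) to benzyl 4-(benzyloxy)-2-hydroxy-6-pentylbenzoate F4 and then methylated (MeI, K2CO3, DMF) to benzyl 4-(benzyloxy)-2-methoxy-6-pentylbenzoate F5. Saponification of the hindered ester (KOH, aqueous DMSO, 90 °C) gives 4-(benzyloxy)-2-methoxy-6-pentylbenzoic acid F6. Esterification of F6 with O4 of a second portion of 9, through the mixed anhydride made with trifluoroacetic anhydride in toluene, gives benzyl 4-{[4-(benzyloxy)-2-methoxy-6-pentylbenzoyl]oxy}-2-hydroxy-6-pentylbenzoate F7. Methylation of its single hydrogen-bonded hydroxyl (MeI, K2CO3, DMF) comes back to the route at 15.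

Step 7. Alkylation of the two hydrogen-bonded hydroxyls may stall, or the depside may be cleaved under base by elimination from the ring A ortho phenoxide (quinone-ketene pathway) before it is methylated. The fallback places both methyl groups before the depside bond exists. It sets out from 9, which is allylated at the free para hydroxyl (allyl bromide, K2CO3, acetone) to benzyl 4-(allyloxy)-2-hydroxy-6-pentylbenzoate F8. Methylation (MeI, K2CO3, DMF) gives benzyl 4-(allyloxy)-2-methoxy-6-pentylbenzoate F9, and deallylation with catalytic Pd(PPh3)4 and morpholine gives benzyl 4-hydroxy-2-methoxy-6-pentylbenzoate F10. Esterification of F10 with 4-(benzyloxy)-2-methoxy-6-pentylbenzoic acid F6 (prepared from 9 as in the fallback for step 4), using trifluoroacetic anhydride in toluene, comes back to the route at 15, so no base touches the finished depside.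

Further compounds
F1 | step 5 | 7-hydroxy-2,2-dimethyl-5-pentyl-4H-1,3-benzodioxin-4-one | CCCCCc1cc(O)cc2c1C(=O)OC(C)(C)O2
F2 | step 5 | 7-(benzyloxy)-2,2-dimethyl-5-pentyl-4H-1,3-benzodioxin-4-one | CCCCCc1cc(OCc3ccccc3)cc2c1C(=O)OC(C)(C)O2
F3 | step 5 | 4-(benzyloxy)-2-hydroxy-6-pentylbenzoic acid | CCCCCc1cc(OCc2ccccc2)cc(O)c1C(=O)O
F4 | step 4 | benzyl 4-(benzyloxy)-2-hydroxy-6-pentylbenzoate | CCCCCc1cc(OCc2ccccc2)cc(O)c1C(=O)OCc1ccccc1
F5 | step 4 | benzyl 4-(benzyloxy)-2-methoxy-6-pentylbenzoate | CCCCCc1cc(OCc2ccccc2)cc(OC)c1C(=O)OCc1ccccc1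
F6 | step 4 | 4-(benzyloxy)-2-methoxy-6-pentylbenzoic acid | CCCCCc1cc(OCc2ccccc2)cc(OC)c1C(=O)O
F7 | step 4 | benzyl 4-{[4-(benzyloxy)-2-methoxy-6-pentylbenzoyl]oxy}-2-hydroxy-6-pentylbenzoate | CCCCCc1cc(OCc2ccccc2)cc(OC)c1C(=O)Oc1cc(CCCCC)c(C(=O)OCc2ccccc2)c(O)c1
F8 | step 7 | benzyl 4-(allyloxy)-2-hydroxy-6-pentylbenzoate | CCCCCc1cc(OCC=C)cc(O)c1C(=O)OCc1ccccc1
F9 | step 7 | benzyl 4-(allyloxy)-2-methoxy-6-pentylbenzoate | CCCCCc1cc(OCC=C)cc(OC)c1C(=O)OCc1ccccc1
F10 | step 7 | benzyl 4-hydroxy-2-methoxy-6-pentylbenzoate | CCCCCc1cc(O)cc(OC)c1C(=O)OCc1ccccc1
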